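C1 ketone, C2–C3 methylenes, C4 (CH3)/C5 oxirane, C6 lactone CH–O, C7=C11 butenolide olefin, C8 propionate carbon, C9 CH2, C10 (CH3, OAc), C12 lactone C=O, C13 CH2OAc.
Enabling feature: in the ten-membered ring C3 is β to the C1 carbonyl and also bonded to the fully substituted oxirane carbon C4. C3–C4 is therefore the bond a C4 oxiranyl radical makes on adding to the CH2 end of a C1 vinyl ketone, and a carboxyl group on C4 is the radical source.
Cuts, in order: C3–C4; C13–OAc together with C7=C11 (back to a 7,8-epoxy-α-methylene lactone); C7–C11 and O–C12 (lactone ring); C6–C7 (east C4–C6 enal plus west C7–C10/C1–C3 alkyne); C9–C10 and C1–C2 inside the west fragment.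
Forward: the chain is joined at C6–C7, the oxirane is made next, then the γ-lactone ring, and the ten-membered carbocycle last.
Stereochemistry: C10 comes from (S)-lactic acid (self-regeneration of the stereocentre) and C6 from a catalytic asymmetric alkynylation. C4/C5 come from a hydroxyl-directed epoxidation under A(1,3) control, and C8 from a face-selective epoxidation of a geometrically defined C7=C8 alkylidene. C4 is formed again in the key step under control of C5/C6.

Key step: step 21

Remark 1: the C1 carbinol carbon of compounds 13–25 is carried as a mixture of epimers because step 18 turns it into the ketone, so its descriptor is left open in the SMILES.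
Remark 2: the (S,S) antipode of ProPhenol is assumed to deliver the alkynyl group to the Si face of enal 5; this assignment would be checked on a simple alkyne first.
Remark 3: "the exocyclic carbon on C4" means the CH2O carbon of the east fragment, which becomes the carboxyl carbon and leaves as CO2.

Step 1
Reactants: 1 (E)-4-acetoxy-2-methylbut-2-enal
Product: 2 (E)-4-hydroxy-3-methylbut-2-enyl acetate
Conditions: NaBH4, CeCl3·7H2O, MeOH, 0 °C
Reagents that add atoms: none
Why: Luche 1,2-reduction of an enal, which should leave the E olefin and the acetate untouched.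

Step 2
Reactants: 2 (E)-4-hydroxy-3-methylbut-2-enyl acetate
Product: 3 (E)-4-(tert-butyldimethylsilyloxy)-3-methylbut-2-enyl acetate
Conditions: TBSCl, imidazole, DMF, rt
Reagents that add atoms: tert-butyldimethylsilyl chloride, CC(C)(C)[Si](C)(C)Cl
Why: Routine silyl ether protection of a primary allylic alcohol, which masks the exocyclic carbon on C4 until the end game.

Step 3
Reactants: 3 (E)-4-(tert-butyldimethylsilyloxy)-3-methylbut-2-enyl acetate
Product: 4 (E)-4-(tert-butyldimethylsilyloxy)-3-methylbut-2-en-1-ol
Conditions: K2CO3 (0.2 equiv), MeOH, 0 °C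
Reagents that add atoms: none
Why: Base-catalysed transesterification (Zemplén-type methanolysis) frees the C6 hydroxyl while the silyl ether is inert.

Step 4
Reactants: 4 (E)-4-(tert-butyldimethylsilyloxy)-3-methylbut-2-en-1-ol
Product: 5 (E)-4-(tert-butyldimethylsilyloxy)-3-methylbut-2-enal (east fragment, C4–C6)
Conditions: MnO2, CH2Cl2, rt
Reagents that add atoms: none
Why: Allylic alcohol oxidation with MnO2 stops at the enal and should keep the E geometry, with the C4 methyl cis to C6.

Step 5
Reactants: 6 (S)-lactic acid; 7 pivalaldehyde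
Product: 8 (2S,5S)-2-tert-butyl-5-methyl-1,3-dioxolan-4-one (cis)
Conditions: p-TsOH (cat.), pentane, reflux, water separator; low-temperature crystallisation
Reagents that add atoms: none
Why: Acid-catalysed acetalisation of an α-hydroxy acid stores the lactic acid chirality in the acetal centre (self-regeneration of stereocentres), and the cis isomer is purified by crystallisation.

Step 6
Reactants: 8 (2S,5S)-2-tert-butyl-5-methyl-1,3-dioxolan-4-one; 9 propargyl bromide
Product: 10 (2S,5R)-2-tert-butyl-5-methyl-5-(prop-2-ynyl)-1,3-dioxolan-4-one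
Conditions: LiN(iPr)2, THF, −78 °C; then 9, −78 → −30 °C
Reagents that add atoms: none
Why: Enolate alkylation in which the reactive halide enters anti to the tert-butyl group, forming C9–C10 and fixing the quaternary C10 in the configuration of the target.

Step 7
Reactants: 10 (2S,5R)-2-tert-butyl-5-methyl-5-(prop-2-ynyl)-1,3-dioxolan-4-one; 11 vinylmagnesium bromide
Product: 13 (4R)-4-methylhept-1-en-6-yne-3,4-diol (both carbinol epimers), via lactol 12 (not isolated)
Conditions: iBu2AlH (1.1 equiv), CH2Cl2, −78 °C; then 11 (5 equiv), THF, −78 °C → rt; aq. potassium sodium tartrate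
Reagents that add atoms: none
Why: One-pot partial reduction and Grignard addition, in which the aluminated lactol collapses on warming to the α-oxido aldehyde and is vinylated (C1–C2), while the liberated pivalaldehyde merely consumes reagent and C10 is not touched.

Step 8
Reactants: 13 (4R)-4-methylhept-1-en-6-yne-3,4-diol
Product: 14 (4R)-3-(tert-butyldimethylsilyloxy)-4-methylhept-1-en-6-yn-4-ol
Conditions: TBSCl, imidazole, DMF, rt
Reagents that add atoms: tert-butyldimethylsilyl chloride, CC(C)(C)[Si](C)(C)Cl
Why: Silylation discriminates the secondary allylic hydroxyl (C1) from the tertiary one (C10) on steric grounds, which masks the future enone as an allylic silyl ether.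

Step 9
Reactants: 14 (4R)-3-(tert-butyldimethylsilyloxy)-4-methylhept-1-en-6-yn-4-ol
Product: 15 (4R)-3-(tert-butyldimethylsilyloxy)-4-methylhept-1-en-6-yn-4-yl acetate (west fragment, C7–C10 and C1–C3)
Conditions: Ac2O, Et3N, DMAP (1 equiv), CH2Cl2, 40 °C
Reagents that add atoms: acetic anhydride, CC(=O)OC(C)=O
Why: DMAP-promoted (Steglich-type) acylation of a tertiary alcohol needs forcing conditions, so it is done here, where no base-labile group is yet present.

Step 10
Reactants: 5 (E)-4-(tert-butyldimethylsilyloxy)-3-methylbut-2-enal; 15 west alkyne acetate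
Product: 16 (4R,8R,9E)-3,11-bis(tert-butyldimethylsilyloxy)-8-hydroxy-4,10-dimethylundeca-1,9-dien-6-yn-4-yl acetate (target numbering: 6R, 10R)
Conditions: (S,S)-ProPhenol (20 mol%), Me2Zn (3 equiv), Ph3PO (40 mol%), 15 (1.3 equiv), toluene, 4 °C
Reagents that add atoms: none
Why: Catalytic asymmetric alkynylation of an enal with a dinuclear zinc–ProPhenol catalyst forms C6–C7, sets C6 by Si-face delivery of the zinc alkynylide, and tolerates acetate and silyl ethers.

Step 11
Reactants: 16 C6 propargylic/allylic alcohol
Product: 17 4,5-epoxy-6-ol (target numbering: 4R,5R,6S,10R; oxirane O syn to the C6 hydroxyl, C4 methyl cis to C6)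
Conditions: mCPBA, Na2HPO4 (buffer), CH2Cl2, 0 °C
Reagents that add atoms: 3-chloroperbenzoic acid, O=C(OO)c1cccc(Cl)c1
Why: Hydroxyl-directed peracid epoxidation, in which A(1,3) strain with the cis C4 methyl fixes the rotamer with C6–H in the olefin plane, so oxygen should be delivered on the hydroxyl face (threo product, setting C4 and C5) while the monosubstituted vinyl group and the alkyne are much slower.

Step 12
Reactants: 17 4,5-epoxy-6-ol alkyne
Product: 18 (Z)-7-tributylstannyl-7,8-alkene (tin on C7, C9 syn to tin, H on C8 syn to C6; other centres unchanged)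
Conditions: [Cp*RuCl]4 (2.5 mol%), Bu3SnH (1.1 equiv, slow addition), CH2Cl2, rt
Reagents that add atoms: tributyltin hydride, CCCC[SnH](CCCC)CCCC
Why: Ruthenium-catalysed trans-hydrostannation of a propargylic alcohol, in which the O–H···Cl–Ru hydrogen bond should steer tin to the proximal carbon C7 and trans addition defines the olefin geometry that later decides C8.

Step 13
Reactants: 18 (Z)-C7 alkenylstannane; 19 methyl 2-bromoacrylate
Product: 21 α-methylene-β-alkylidene-γ-butyrolactone (C11=C13H2 and C7=C8 exocyclic; C9 syn to C11), via hydroxy ester 20 (not isolated)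
Conditions: 19, Pd(PPh3)4 (10 mol%), Cu(O2CC4H3S) (CuTC), [NBu4][Ph2PO2], DMF, rt; then PPTS (cat.), benzene, 40 °C; used at once
Reagents that add atoms: none
Why: Copper-assisted Stille coupling under neutral, tin-scavenging conditions forms C7–C11 with retention of olefin geometry, and mild acid-catalysed lactonisation of the γ-hydroxy acrylate then closes the lactone ring (O–C12).

Step 14
Reactants: 21 α-methylene-β-alkylidene lactone
Product: 22 7,8-epoxide of 21 (spiro-oxirane, O anti to the C5 substituent on C6; 8S)
Conditions: dimethyldioxirane (1.1 equiv, acetone solution), CH2Cl2, −40 → 0 °C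
Reagents that add atoms: dimethyldioxirane, CC1(C)OO1
Why: Electrophilic epoxidation should pick the only electron-rich trisubstituted olefin (C7=C8), since C11=C13 is acrylate-like and the vinyl group is monosubstituted; it should attack the ring face away from the C5 substituent on C6, which with the fixed olefin geometry sets C8.

Step 15
Reactants: 22 7,8-epoxy-α-methylene lactone
Product: 23 13-acetoxy-8-hydroxy-7(11)-butenolide (8S)
Conditions: Pd(PPh3)4 (5 mol%), AcOH (2 equiv), THF, 0 °C
Reagents that add atoms: acetic acid, CC(=O)O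
Why: Tsuji–Trost-type 1,4-addition of a carboxylic acid to a vinyl epoxide, in which zerovalent palladium ionises the allylic C7–O bond and acetate attacks the primary terminus C13, so the tetrasubstituted C7=C11 olefin and the C13 acetate arise together while the untouched C8–O bond keeps its configuration.

Step 16
Reactants: 23 13-acetoxy-8-hydroxy butenolide
Product: 24 8-propionate (all three acyl groups in place, both silyl ethers intact)
Conditions: (EtCO)2O, pyridine, DMAP (5 mol%), CH2Cl2, 0 °C
Reagents that add atoms: propionic anhydride, CCC(=O)OC(=O)CC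
Why: Catalysed acylation of the only free hydroxyl, run cold and fast so that it outruns acetyl migration from C10 and deprotonation at C6.

Step 17
Reactants: 24 bis-silyl ether triester
Product: 25 diol (C1–OH and CH2OH on C4)
Conditions: HF·pyridine, pyridine, THF, 0 °C → rt
Reagents that add atoms: none
Why: Buffered fluoride desilylation removes both silyl groups in one operation under slightly acidic conditions, which epoxides and esters tolerate and which disfavour the base-promoted shift of the C10 acetyl group to C1–OH.

Step 18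
Reactants: 25 diol
Product: 26 C1 vinyl ketone carrying the C4 carbaldehyde
Conditions: Dess–Martin periodinane (3 equiv), pyridine (buffer), CH2Cl2, 0 °C → rt
Reagents that add atoms: none
Why: Dess–Martin oxidation converts the allylic alcohol into the enone and the epoxy alcohol into the non-enolisable epoxy aldehyde in one neutral step, which also erases the C1 stereocentre.

Step 19
Reactants: 26 keto aldehyde
Product: 27 C4 glycidic acid
Conditions: NaClO2, NaH2PO4, 2-methyl-2-butene, t-BuOH/H2O, 0 °C; used without storage
Reagents that add atoms: sodium chlorite, [Na+].[O-]Cl=O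
Why: Pinnick oxidation is selective for the aldehyde, the scavenger protects the olefins from hypochlorous acid, and the cold buffered medium should avoid decarboxylative opening of the glycidic acid.

Step 20
Reactants: 27 glycidic acid; 28 N-hydroxyphthalimide
Product: 29 C4 glycidic N-(acyloxy)phthalimide tethered to the C1 vinyl ketone
Conditions: 28, N,N'-diisopropylcarbodiimide, DMAP (5 mol%), CH2Cl2, 0 °C
Reagents that add atoms: none
Why: Carbodiimide (Steglich-type) esterification is the standard entry to redox-active esters and runs under near-neutral conditions that the enone, epoxide and butenolide should survive.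

Step 21
Reactants: 29 C4 glycidic N-(acyloxy)phthalimide
Product: 30 CNP0285168.1 (4R,5R,6S,8S,10R)
Conditions: Ru(bpy)3(PF6)2 (2 mol%), Hantzsch ester (1.5 equiv), degassed CH2Cl2, 1 mM (29 added over 10 h), blue LEDs (450 nm), 20 °C, no amine
Reagents that add atoms: none
Why: Proposed new method: the excited ruthenium complex is quenched by the Hantzsch ester to [Ru(bpy)3]+, which passes one electron to the phthalimide ester; N–O cleavage and loss of CO2 leave a σ-type oxiranyl radical at C4 that adds to the CH2 terminus (C3) of the C1 vinyl ketone, and the C2 α-keto radical then takes hydrogen from the oxidised Hantzsch ester. The closest known reaction types are the reductive decarboxylative Giese reaction of N-(acyloxy)phthalimides, its use for macrocyclisation onto acrylates and enones, and intermolecular additions of oxiranyl radicals to electron-poor olefins, but the three have not been combined. The ten-membered carbocycle closes in the 10-endo-trig mode, the usual course of radical macrocyclisation onto an unsubstituted enone terminus. C4 is the only new stereocentre: the pyramidal radical should invert faster than it cyclises, and bonding to C3 trans to the C6 substituent on C5 is expected because that face is open and the trans-disubstituted oxirane gives the less strained ring. The step needs attack at the vinyl ketone only and cyclisation ahead of hydrogen capture, oxirane scission or dimerisation: the nucleophilic α-oxy radical is polarity-matched to the enone, the tetrasubstituted C7=C11 olefin is shielded, the amine-free medium spares the base-labile C6–H/epoxide array, and high dilution with slow addition suppresses bimolecular paths.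

Compound list
1 | (E)-4-acetoxy-2-methylbut-2-enal | CC(=O)OC/C=C(\C)C=O | starting material
2 | (E)-4-hydroxy-3-methylbut-2-enyl acetate | CC(=O)OC/C=C(\C)CO | intermediate
3 | (E)-4-(tert-butyldimethylsilyloxy)-3-methylbut-2-enyl acetate | CC(=O)OC/C=C(\C)CO[Si](C)(C)C(C)(C)C | intermediate
4 | (E)-4-(tert-butyldimethylsilyloxy)-3-methylbut-2-en-1-ol | OC/C=C(\C)CO[Si](C)(C)C(C)(C)C | intermediate
5 | (E)-4-(tert-butyldimethylsilyloxy)-3-methylbut-2-enal | O=C/C=C(\C)CO[Si](C)(C)C(C)(C)C | intermediate
6 | (S)-lactic acid | C[C@H](O)C(=O)O | starting material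
7 | pivalaldehyde | CC(C)(C)C=O | starting material
8 | (2S,5S)-2-tert-butyl-5-methyl-1,3-dioxolan-4-one | C[C@@H]1O[C@H](C(C)(C)C)OC1=O | intermediate
9 | propargyl bromide | C#CCBr | starting material
10 | (2S,5R)-2-tert-butyl-5-methyl-5-(prop-2-ynyl)-1,3-dioxolan-4-one | C#CC[C@@]1(C)O[C@H](C(C)(C)C)OC1=O | intermediate
11 | vinylmagnesium bromide | C=C[Mg]Br | starting material
12 | (2S,5R)-2-tert-butyl-5-methyl-5-(prop-2-ynyl)-1,3-dioxolan-4-ol (lactol, formed as its aluminium alkoxide) | C#CC[C@@]1(C)O[C@H](C(C)(C)C)OC1O | intermediate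
13 | (4R)-4-methylhept-1-en-6-yne-3,4-diol (carbinol epimers) | C=CC(O)[C@](C)(O)CC#C | intermediate
14 | (4R)-3-(tert-butyldimethylsilyloxy)-4-methylhept-1-en-6-yn-4-ol | C=CC(O[Si](C)(C)C(C)(C)C)[C@](C)(O)CC#C | intermediate
15 | (4R)-3-(tert-butyldimethylsilyloxy)-4-methylhept-1-en-6-yn-4-yl acetate | C=CC(O[Si](C)(C)C(C)(C)C)[C@](C)(OC(C)=O)CC#C | intermediate
16 | (4R,8R,9E)-3,11-bis(tert-butyldimethylsilyloxy)-8-hydroxy-4,10-dimethylundeca-1,9-dien-6-yn-4-yl acetate | C=CC(O[Si](C)(C)C(C)(C)C)[C@](C)(OC(C)=O)CC#C[C@H](O)/C=C(\C)CO[Si](C)(C)C(C)(C)C | intermediate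
17 | 4,5-epoxy-6-ol of 16 (4R,5R,6S,10R, target numbering) | C=CC(O[Si](C)(C)C(C)(C)C)[C@](C)(OC(C)=O)CC#C[C@H](O)[C@H]1O[C@]1(C)CO[Si](C)(C)C(C)(C)C | intermediate
18 | (Z)-7-tributylstannyl-7,8-alkene of 17 | C=CC(O[Si](C)(C)C(C)(C)C)[C@](C)(OC(C)=O)C/C=C(\[Sn](CCCC)(CCCC)CCCC)[C@H](O)[C@H]1O[C@]1(C)CO[Si](C)(C)C(C)(C)C | intermediate
19 | methyl 2-bromoacrylate | C=C(Br)C(=O)OC | starting material
20 | C7-(1-methoxycarbonylvinyl) hydroxy diene ester | C=CC(O[Si](C)(C)C(C)(C)C)[C@](C)(OC(C)=O)C/C=C(\C(=C)C(=O)OC)[C@H](O)[C@H]1O[C@]1(C)CO[Si](C)(C)C(C)(C)C | intermediate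
21 | α-methylene-β-alkylidene-γ-butyrolactone (C9 syn to C11) | C=CC(O[Si](C)(C)C(C)(C)C)[C@](C)(OC(C)=O)C/C=C1\C(=C)C(=O)O[C@@H]1[C@H]1O[C@]1(C)CO[Si](C)(C)C(C)(C)C | intermediate
22 | 7,8-epoxy-α-methylene lactone (O anti to C5, 8S) | C=CC(O[Si](C)(C)C(C)(C)C)[C@](C)(OC(C)=O)C[C@@H]1O[C@]12C(=C)C(=O)O[C@@H]2[C@H]2O[C@]2(C)CO[Si](C)(C)C(C)(C)C | intermediate
23 | 13-acetoxy-8-hydroxy-7(11)-butenolide | C=CC(O[Si](C)(C)C(C)(C)C)[C@](C)(OC(C)=O)C[C@H](O)C1=C(COC(C)=O)C(=O)O[C@@H]1[C@H]1O[C@]1(C)CO[Si](C)(C)C(C)(C)C | intermediate
24 | 8-propionate of 23 | C=CC(O[Si](C)(C)C(C)(C)C)[C@](C)(OC(C)=O)C[C@H](OC(=O)CC)C1=C(COC(C)=O)C(=O)O[C@@H]1[C@H]1O[C@]1(C)CO[Si](C)(C)C(C)(C)C | intermediate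
25 | diol (C1–OH, CH2OH on C4) | C=CC(O)[C@](C)(OC(C)=O)C[C@H](OC(=O)CC)C1=C(COC(C)=O)C(=O)O[C@@H]1[C@H]1O[C@]1(C)CO | intermediate
26 | C1 vinyl ketone / C4 carbaldehyde | C=CC(=O)[C@](C)(OC(C)=O)C[C@H](OC(=O)CC)C1=C(COC(C)=O)C(=O)O[C@@H]1[C@H]1O[C@]1(C)C=O | intermediate
27 | C4 glycidic acid | C=CC(=O)[C@](C)(OC(C)=O)C[C@H](OC(=O)CC)C1=C(COC(C)=O)C(=O)O[C@@H]1[C@H]1O[C@]1(C)C(=O)O | intermediate
28 | N-hydroxyphthalimide | O=C1c2ccccc2C(=O)N1O | starting material
29 | C4 glycidic N-(acyloxy)phthalimide (precursor of the key step) | C=CC(=O)[C@](C)(OC(C)=O)C[C@H](OC(=O)CC)C1=C(COC(C)=O)C(=O)O[C@@H]1[C@H]1O[C@]1(C)C(=O)ON1C(=O)c2ccccc2C1=O | intermediate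
30 | CNP0285168.1 | CCC(=O)O[C@H]1C[C@@](C)(OC(C)=O)C(=O)CC[C@@]2(C)O[C@@H]2[C@H]2OC(=O)C(COC(C)=O)=C12 | target

Total step count: 21. Longest linear sequence: 17 steps (steps 5–21, from (S)-lactic acid).

Steps most likely to fail

1. Step 21.
- Risk: the C4 oxiranyl radical may be consumed before ring closure by hydrogen capture, by C–O scission of the oxirane to an α-keto radical, or by intermolecular addition. Closure may also occur on the wrong face at C4.
- Fallback: known chemistry in which the ring is closed at C2=C3 by olefin metathesis and the exocyclic carbon on C4 is kept as C3. It sets out from 24.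
- Short contact with pyridine-buffered HF·pyridine at 0 °C should cleave only the primary silyl ether to give primary alcohol F1, and Dess–Martin oxidation gives epoxy aldehyde F2.
- Neutral rhodium-catalysed methylenation (RhCl(PPh3)3, Me3SiCHN2, 2-propanol, PPh3, THF) gives vinyl epoxide F3.
- Removal of the remaining silyl group gives allylic alcohol F4, and a second Dess–Martin oxidation gives vinyl ketone F5.
- Ring-closing metathesis (second-generation Hoveyda–Grubbs catalyst, toluene, 1 mM, 80 °C) gives the ten-membered 2,3-enone F6.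
- Conjugate reduction with [(Ph3P)CuH]6 saturates C2–C3 and comes back to the route at 30.

2. Step 13.
- Risk: transmetalation at the hindered, hydroxyl-flanked stannane may be slow enough for protodestannylation to take over. The hydroxy ester may be reluctant to adopt the crowded s-cis shape needed for lactonisation, and the cross-conjugated diene may dimerise by cycloaddition.
- Fallback: the ester bond is made first, so that the C–C bond forms intramolecularly. It sets out from 18.
- Acylation of the C6 hydroxyl with 2-bromoacryloyl chloride and 2,6-lutidine at −20 °C gives 2-bromoacrylate ester F7.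
- Intramolecular Stille closure of the five-membered ring (Pd2(dba)3, AsPh3, THF, high dilution) comes back to the route at 21 without a separate lactonisation.

3. Step 14.
- Risk: facial selectivity of the epoxidation at C7=C8 may be poor, which would scramble C8, or the other olefins may be oxidised competitively.
- Fallback: C8 is set by reagent control instead of substrate control. It sets out from 23 obtained as a mixture of C8 epimers through steps 14 and 15.
- Dess–Martin oxidation gives C8 ketone F8.
- Corey–Bakshi–Shibata reduction with the (R)-methyl oxazaborolidine and catecholborane in toluene at −78 °C treats the butenolide carbon C7 as the large group and C9 as the small one. It comes back to the route at 23 as the 8S alcohol.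

Further compounds
F1 | step 21 | primary alcohol (C1 silyl ether kept) | C=CC(O[Si](C)(C)C(C)(C)C)[C@](C)(OC(C)=O)C[C@H](OC(=O)CC)C1=C(COC(C)=O)C(=O)O[C@@H]1[C@H]1O[C@]1(C)CO
F2 | step 21 | epoxy aldehyde | C=CC(O[Si](C)(C)C(C)(C)C)[C@](C)(OC(C)=O)C[C@H](OC(=O)CC)C1=C(COC(C)=O)C(=O)O[C@@H]1[C@H]1O[C@]1(C)C=O
F3 | step 21 | vinyl epoxide | C=CC(O[Si](C)(C)C(C)(C)C)[C@](C)(OC(C)=O)C[C@H](OC(=O)CC)C1=C(COC(C)=O)C(=O)O[C@@H]1[C@H]1O[C@]1(C)C=C
F4 | step 21 | allylic alcohol | C=CC(O)[C@](C)(OC(C)=O)C[C@H](OC(=O)CC)C1=C(COC(C)=O)C(=O)O[C@@H]1[C@H]1O[C@]1(C)C=C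
F5 | step 21 | vinyl ketone | C=CC(=O)[C@](C)(OC(C)=O)C[C@H](OC(=O)CC)C1=C(COC(C)=O)C(=O)O[C@@H]1[C@H]1O[C@]1(C)C=C
F6 | step 21 | ten-membered 2,3-enone (2,3-didehydro target) | CCC(=O)O[C@H]1C[C@@](C)(OC(C)=O)C(=O)C=C[C@@]2(C)O[C@@H]2[C@H]2OC(=O)C(COC(C)=O)=C12
F7 | step 13 | 2-bromoacrylate ester of 18 | C=CC(O[Si](C)(C)C(C)(C)C)[C@](C)(OC(C)=O)C/C=C(\[Sn](CCCC)(CCCC)CCCC)[C@H](OC(=O)C(Br)=C)[C@H]1O[C@]1(C)CO[Si](C)(C)C(C)(C)C
F8 | step 14 | C8 ketone | C=CC(O[Si](C)(C)C(C)(C)C)[C@](C)(OC(C)=O)CC(=O)C1=C(COC(C)=O)C(=O)O[C@@H]1[C@H]1O[C@]1(C)CO[Si](C)(C)C(C)(C)C
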